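The flask held more coupling partner than substrate, so I counted turnovers to see what that was worth.

    coupling partner + free catalyst ⇌ catalyst intermediate A (K1 = 380 M⁻¹, k1 = 130 M⁻¹ min⁻¹)
    catalyst intermediate A ⇌ catalyst intermediate B (K2 = 0.46, k2 = 26 min⁻¹)
    substrate + catalyst intermediate B → catalyst intermediate C (k3 = 240 M⁻¹ min⁻¹)
    catalyst intermediate C → free catalyst + target (k4 = 130 min⁻¹)
    target ⇌ isomer of the product (K5 = 1.9, k5 = 0.075 min⁻¹)
    precatalyst → free catalyst (k6 = 0.66 min⁻¹)

substrate 0.10 M; coupling partner 0.130 M; precatalyst 2.0 mM; time 2.0 d

- the reaction counts as stopped when no species that holds the substrate changes by six tenths of a point or more over the second half of the time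
- run time (flask): 2.0 d

- the state of affairs at 2.0 d: stopped, and by what, or still going (it is still moving / forward and back rates have come level / no working catalyst is left / the coupling partner has run out first / all of the substrate has reacted)
- part of the substrate gone at 2.0 d
- the target standing at 2.0 d, as a percentage of the substrate charged

Each round of the catalyst spends one coupling partner and one substrate. So c(coupling partner)/c(precatalyst) came to 65.0 rounds per catalyst, my turnover allowance: the rounds the charged partner can pay for. The substrate needed 50.0, fewer, which made it the limiting reagent and put my upper bound on conversion at 100%.

For the lower bound I took steps 1 and 2 as balanced at the final partner level, which put 29.7% of the catalyst in catalyst intermediate B. That gave the substrate a pseudo-first-order constant of 0.143 min⁻¹, and 2.0 d held about 594 of its half-lives. This floor was rough, resting on an equilibrium share, but the time was far longer than that half-life, so I closed the bracket at full conversion. The target could then stand anywhere up to the full charge, until step 5 tightened it: the relaxation half-life of 0.101 h is shorter than the time, so both bounds met at 1/(1+K5), 34.5%.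

The forecast said all of the substrate has reacted, with conversion 100% and target 34.5%, inside my bracket, starting from “The coupling partner is in excess”.

The simulation gave all of the substrate has reacted, with conversion 100% and target 34.5%.

In this flask the conversion was far along at 0.401 h, earlier than the time, and the relaxation half-life of 0.101 h is shorter than the time. Spending 50.0 of the 65.0 rounds left 23.1% of the partner by count; subtracting what catalyst intermediates A and B hold gives 21.6%, and the flask read 22%. The target moved by 5 points at 0.152 M of substrate or 0.0855 M of partner.

The neighbour charged with 0.17 M of substrate needed 85.0 rounds, more than the allowance, so I expected conversion of 76.5%, substrate left at 23.5% and target at 26.4%. It gave 0% partner, 24% substrate and 26.4% target.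

All constants are invented; the flask was simulated.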